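## Structural features

Mollicellin A (20, C21H18O7) is a tetracyclic depsidone in which benzene ring A and benzene ring B are joined by a diaryl ether oxygen and by an ester, the two links closing the central seven-membered dioxepinone. Ring B is hexasubstituted and carries a fused 2,2-dimethyl-2,3-dihydropyran-4-one, numbered here as a chromanone: O-1, C-2 (gem-dimethyl), C-4 (ketone), C-5 (methyl), C-6 (ether oxygen), C-7 (ester oxygen), C-8 (H). Ring A is pentasubstituted and is numbered here C-1 (methyl), C-2 (H), C-3 (OH), C-4 (CHO), C-5 (ether oxygen), C-6 (lactone carbonyl). The molecule has no stereocentre, because C-2 of the pyranone bears two methyl groups, so the only stereochemical element of the route is the alkene geometry of 10. Three groups are fragile: the aldehyde ortho to a free phenol, the aryl ester of the dioxepinone (labile to hydroxide, alkoxide and amines), and the chromanone, which enolises, opens by retro-oxa-Michael reaction under strong base and has a tertiary alkyl aryl ether that strong Lewis acids can cleave. The real difficulty is the diaryl ether oxygen, which sits between four ortho substituents (CHO and lactone carbonyl on ring A, methyl and ester oxygen on ring B), so that an intermolecular aryl–oxygen coupling is badly hindered; a second difficulty is the 1,2,4-trioxygenated ring B, whose three oxygens must be told apart. The key step exploits the fact that ring A shares C-5 and C-6 with the dioxepinone. A ring B catechol with an ynol ether on O-6 and a but-2-ynoate on O-7 therefore already holds ring A C-5, C-4, C-6 and C-1 and every atom of the seven-membered ring, and only C-2 and C-3 have to come from outside.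

## Logic of the disconnections

20 from 19: the ethyl–oxygen bond at ring A C-3 is cut. The phenol next to the aldehyde is carried as an ether because a free ortho-formyl phenol would not survive the metal-catalysed step; cutting here leaves a last step that is a single deprotection on the finished skeleton. The forward step needs a dealkylation that is directed by chelation to the aldehyde and spares the lactone, the diaryl ether and the pyranone ether.

19 from 17 (through 18): the C-2–silicon bond and the two acetal C–O bonds are cut. Silicon is only a steering group for the ring synthesis, and the acetal masks the aldehyde and supplies steric bulk, so both auxiliaries disappear in one operation. The acid treatment must remove both without touching the lactone.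

17 from 15 and 16: three ring A C–C bonds are cut, namely C-5–C-6, C-1–C-2 and C-3–C-4. This removes ring A and the dioxepinone together and turns the crowded diaryl ether into an ordinary O–C(sp) bond that is already in place, so a tetracycle becomes a bicycle with two alkyne arms. The forward cycloaddition must accept a tether that closes a seven-membered ring, and must insert 16 in one orientation only.

15 from 12 and 13: the ester C–O bond at O-7 is cut, because it is the most easily made bond of the precursor and releases a commercial four-carbon acid. The acylation must run without free carboxylic acid, which would add to the ynol ether; this is why 13 is first converted into 14.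

12 from 11, 11 from 10, and 10 from 7 and 9: the allyl–oxygen bond is cut first, then the O-6–C(sp) bond is traced back to a copper-catalysed C(sp2)–O coupling followed by loss of HBr. This reduces the ynol ether to a phenol and a three-carbon dibromoalkene. O-7 carries an allyl group during this sequence, because a silyl or acyl group would migrate to the neighbouring O-6 under the basic coupling conditions and send the alkyne to the wrong oxygen. The demand is a deallylation under neutral palladium catalysis that the ynol ether and the acetal tolerate.

9 from 8: the C=C bond is cut (dibromo-olefination), which leads to a commercial aldehyde. The acetal must survive the phosphorus halide by-products.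

7 from 6 and 6 from 5: the allyl–oxygen bond and the two methyl–oxygen bonds are cut. Two identical methyl ethers keep the early steps simple, and the two catechol oxygens of 6 are then told apart by acidity: O-7 is para to the ketone and much more acidic than O-6, which is meta to it and next to the methyl group. The forward step must alkylate O-7 only.

5 from 3 and 4: the aryl–C(=O) bond at C-4a and the O-1–C-2 bond are cut. This builds the pyranone in one operation on a phenol that already has all three ring B oxygens. The acylation must go to the ortho position next to the methyl group.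

3 from 1 (through 2): the C–O bond of the phenol is cut, which leads back to a commercial arene. Oxygen is placed at the one ring position of 1 with no ortho neighbour, which is where sterically controlled C–H borylation goes. Starting here avoids a late hydroxylation at C-6 of a 7-hydroxychromanone, which would compete with the more accessible C-8.

## Other disconnections considered

Alternative 1: The cut is the single diaryl ether bond from the ring A oxygen to ring B C-6. Depside A1 (3-hydroxy-5-methyl-4-(3-methylbut-2-enoyl)phenyl 3-formyl-2,4-dihydroxy-6-methylbenzoate) would be oxidised at its ring B phenol, at a graphite anode in a fluorinated alcohol or with PhI(OAc)2. The ring A hydroxyl ortho to the ester would then attack the ring B carbon para to the oxidised phenol and close the dioxepinone to A2 (20 with the pyranone open as a 3-methylbut-2-enoyl ketone beside a free ring B phenol). Base would finally close the pyranone by oxa-Michael addition to give 20.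
- In its favour: it mirrors the likely biosynthesis, and the ester is made by ordinary acylation. Ring B needs no oxygen at C-6 at all, so the catechol construction of steps 1 to 4 disappears. In step economy it is clearly the better plan, at perhaps half the length.
- Against it here: the phenol to be oxidised is ortho-acylated, hydrogen-bonded and therefore electron-poor. The substrate also holds two ring A phenols, an aldehyde and an enone. The nucleophile is a hydroxyl locked between two carbonyl groups, and the carbon attacked lies between a methyl and an acyloxy group. Spiro closure, C–C coupling, quinone formation and solvent capture are all plausible diversions.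
- Comparison: on precedent the two plans are equal, since neither key step has a close model. Structurally, Alternative 1 makes the one most hindered bond of the molecule directly, while the chosen plan never forms an aryl–oxygen bond at the crowded positions and builds two rings and three C–C bonds in one event. Mechanistically the oxidation leaves little to tune beyond electrode and medium, whereas the cycloaddition has catalyst, tether electronics and the steering groups as variables.

Alternative 2: The cuts are two ring A C–C bonds, C-3–C-4 and C-1–C-2 in the ring A numbering used here. 2-Pyrone A3 (benzyl 4-[(7-benzyloxy-2,2,5-trimethyl-4-oxochroman-6-yl)oxy]-5-(dimethoxymethyl)-2-methyl-6-oxo-6H-pyran-3-carboxylate) and ethoxyacetylene A4 would combine in an inverse-demand [4+2] cycloaddition. Loss of the lactone bridge would aromatise the adduct to A5 (benzyl 2-[(7-benzyloxy-2,2,5-trimethyl-4-oxochroman-6-yl)oxy]-3-(dimethoxymethyl)-4-ethoxy-6-methylbenzoate). Removal of both benzyl groups, acetal hydrolysis and closure of the seven-membered lactone would then reach 19, and the last step of the chosen route would follow.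
- In its favour: pyrone–alkyne cycloaddition with decarboxylative aromatisation is an established arene synthesis, and its regiochemistry follows from the polarisation of both partners. On precedent and regiochemical confidence it is better than the chosen plan. The ring A hydrogen arrives directly, so no silicon group is needed, which is also better.
- Equal point: the same ethyl ether ortho to the aldehyde must be cleaved at the end.
- Against it here: A3 is a pentasubstituted pyrone that must already carry the acetal, the ester and the hindered ring B aryloxy group, so the crowded C–O bond is only moved into the pyrone synthesis. The donor aryloxy group lowers the reactivity of the diene, so heat would be needed, and A4 fragments thermally.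
- Comparison: structurally the cycloaddition builds only ring A, so the seven-membered lactone needs a separate closure, whereas the chosen plan closes both rings at once. Mechanistically Alternative 2 is the safer reaction. In step economy it is estimated at three to four steps more than the chosen plan.

Alternative 3: The cuts are three ring A C–C bonds, C-3–C-4, C-5–C-6 and C-2–C-3. Irradiation of diazo ketoester A6 (benzyl 2-diazo-4-methyl-3-oxopent-4-enoate) in the presence of ring B ynol ether A7 (7-(benzyloxy)-6-[(3,3-diethoxyprop-1-yn-1-yl)oxy]-2,2,5-trimethylchroman-4-one) would trigger a Wolff rearrangement to vinylketene A8 (benzyl 3-methyl-2-(oxomethylidene)but-3-enoate). [2+2] addition of A8 to the alkyne of A7, four-electron ring opening and six-electron ring closure, a Danheiser-type benzannulation, would give phenol A9 (benzyl 2-[(7-benzyloxy-2,2,5-trimethyl-4-oxochroman-6-yl)oxy]-3-(diethoxymethyl)-4-hydroxy-6-methylbenzoate). Debenzylation, lactonisation and acetal hydrolysis would then give 20.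
- In its favour: the free ring A phenol is delivered directly, so neither the boron halide dealkylation nor the desilylation is needed, which is better. The regiochemistry is intrinsic to the ketene–ynol ether polarity, which is better. Benzannulation of heteroatom-substituted alkynes with vinylketenes is a known reaction type, which is better on precedent.
- Equal point: A7 would be made by the same copper chemistry as 11.
- Against it here: A8 carries an ester on the ketene carbon, and acyl-substituted ketenes of this kind tend to react as oxadienes in [4+2] mode with electron-rich alkynes. Irradiation must be done in the presence of the ortho-methyl aryl ketone of ring B, which can photoenolise. A6 is a polymerisable isopropenyl ketone.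
- Comparison: structurally the benzannulation makes ring A only, and the seven-membered lactone must still be closed in a separate step, whereas the chosen plan closes both rings at once. Mechanistically it rests on a known reaction type but on an unfavourable ketene. The overall step count is about equal to the chosen plan or one step longer.

Key step: step 10

Assumption: 8 and 16 are taken as purchasable reagents, and the acidity difference between the two phenols of 6 is estimated from their positions relative to the ketone (O-7 para, O-6 meta).

## Route

Step 1
Reactants: 1 2,3-dimethoxytoluene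
Product: 3 3,4-dimethoxy-5-methylphenol, via pinacol boronate 2 (not isolated)
Conditions: [Ir(OMe)(cod)]2 (1 mol %), 4,4'-di-tert-butyl-2,2'-bipyridine (2 mol %), B2pin2 (1.0 equiv), THF, 80 °C; then KHSO5 (as 2KHSO5·KHSO4·K2SO4), acetone–H2O, rt
Reagents that add atoms: bis(pinacolato)diboron, CC1(C)OB(OC1(C)C)B1OC(C)(C)C(C)(C)O1 (boron of 2); potassium peroxymonosulfate, [K+].[O-]S(=O)(=O)OO (phenol oxygen of 3)
Why: Iridium-catalysed C–H borylation is governed by sterics and should take the only ring position of 1 that has no ortho substituent; oxidation of the C–B bond by peroxymonosulfate in the same flask then gives the phenol.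

Step 2
Reactants: 3 3,4-dimethoxy-5-methylphenol; 4 3-methylbut-2-enoic acid
Product: 5 6,7-dimethoxy-2,2,5-trimethylchroman-4-one
Conditions: P2O5, MeSO3H, 70 °C
Reagents that add atoms: none
Why: Friedel–Crafts acylation ortho to the phenol and para to the conjugated 3-methoxy group, followed by oxa-Michael closure of the phenol onto the enone, is the standard one-flask entry to 2,2-dimethylchroman-4-ones from electron-rich phenols; the other ortho position lies between OH and OMe and is para to no oxygen donor.

Step 3
Reactants: 5 6,7-dimethoxy-2,2,5-trimethylchroman-4-one
Product: 6 6,7-dihydroxy-2,2,5-trimethylchroman-4-one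
Conditions: BBr3 (3.5 equiv), CH2Cl2, −78 → 0 °C; aq. NaHCO3
Reagents that add atoms: none
Why: Lewis acid cleavage of aryl methyl ethers should remove both methyl groups; the ring oxygen is conjugated to the ketone and is the least basic ether, and any opened pyranone should reclose by oxa-Michael addition on bicarbonate work-up.

Step 4
Reactants: 6 6,7-dihydroxy-2,2,5-trimethylchroman-4-one
Product: 7 7-(allyloxy)-6-hydroxy-2,2,5-trimethylchroman-4-one
Conditions: allyl bromide (1.05 equiv), KHCO3, DMF, 40 °C
Reagents that add atoms: allyl bromide, C=CCBr
Why: Williamson etherification under a weak base should ionise and alkylate only O-7, which is para to the ketone and far more acidic than the hindered O-6; an allyl ether cannot migrate to O-6 in the basic steps that follow.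

Step 5
Reactants: 8 2,2-diethoxyacetaldehyde
Product: 9 1,1-dibromo-3,3-diethoxyprop-1-ene
Conditions: CBr4, PPh3, CH2Cl2, 0 °C; then Et3N and the aldehyde, −78 → 0 °C
Reagents that add atoms: carbon tetrabromide, BrC(Br)(Br)Br
Why: Ramirez dibromo-olefination (the first stage of the Corey–Fuchs sequence) converts the aldehyde into the gem-dibromoalkene; Et3N buffers the acidic phosphorus bromide by-products that would attack the acetal.

Step 6
Reactants: 7 7-(allyloxy)-6-hydroxy-2,2,5-trimethylchroman-4-one; 9 1,1-dibromo-3,3-diethoxyprop-1-ene
Product: 10 (Z)-7-(allyloxy)-6-[(1-bromo-3,3-diethoxyprop-1-en-1-yl)oxy]-2,2,5-trimethylchroman-4-one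
Conditions: CuI (10 mol %), 2,2'-bipyridine (20 mol %), K3PO4, toluene, 110 °C, dibromoalkene in 1.5-fold excess
Reagents that add atoms: none
Why: Copper-catalysed Ullmann-type C–O coupling of a phenol with a 1,1-dibromoalkene should replace the less hindered bromide (trans to the acetal carbon) with retention, leaving the remaining Br trans to the vinylic H; copper phenoxide couplings are known to accept 2,6-disubstituted phenols.

Step 7
Reactants: 10 (Z)-7-(allyloxy)-6-[(1-bromo-3,3-diethoxyprop-1-en-1-yl)oxy]-2,2,5-trimethylchroman-4-one
Product: 11 7-(allyloxy)-6-[(3,3-diethoxyprop-1-yn-1-yl)oxy]-2,2,5-trimethylchroman-4-one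
Conditions: KOtBu (2.2 equiv), THF, 0 °C → rt; pH 7 buffer
Reagents that add atoms: none
Why: H and Br are anti-periplanar in 10, so E2 dehydrobromination to the ynol ether should be fast; any chromanone enolate or ring-opened phenoxide should return to the chromanone on buffered work-up.

Step 8
Reactants: 11 7-(allyloxy)-6-[(3,3-diethoxyprop-1-yn-1-yl)oxy]-2,2,5-trimethylchroman-4-one
Product: 12 6-[(3,3-diethoxyprop-1-yn-1-yl)oxy]-7-hydroxy-2,2,5-trimethylchroman-4-one
Conditions: Pd(PPh3)4 (5 mol %), morpholine (2 equiv), THF, 0 °C → rt; pH 7 phosphate work-up, used at once
Reagents that add atoms: none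
Why: Tsuji–Trost deallylation: zerovalent palladium ionises the aryl allyl ether (the ketone-stabilised phenoxide is a good leaving group) and morpholine captures the allyl fragment; the medium stays neutral to weakly basic, which the ynol ether and the acetal tolerate.

Step 9
Reactants: 12 6-[(3,3-diethoxyprop-1-yn-1-yl)oxy]-7-hydroxy-2,2,5-trimethylchroman-4-one; 13 but-2-ynoic acid
Product: 15 6-[(3,3-diethoxyprop-1-yn-1-yl)oxy]-2,2,5-trimethyl-4-oxochroman-7-yl but-2-ynoate, via but-2-ynoic anhydride 14 (not isolated)
Conditions: 13 (2.4 equiv), DCC (1.2 equiv), CH2Cl2, 0 °C; then 12, Et3N, DMAP (5 mol %), −20 → 0 °C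
Reagents that add atoms: none
Why: Steglich-type acyl transfer from the preformed symmetrical anhydride to the ammonium phenoxide of 12; preforming 14 means that no free carboxylic acid, which would add across the ynol ether, ever meets 12.

Step 10
Reactants: 15 6-[(3,3-diethoxyprop-1-yn-1-yl)oxy]-2,2,5-trimethyl-4-oxochroman-7-yl but-2-ynoate; 16 ethoxy(trimethylsilyl)acetylene
Product: 17 silylated O-ethylmollicellin A diethyl acetal (ring A: 1-methyl-2-trimethylsilyl-3-ethoxy-4-diethoxymethyl)
Conditions: Cp*RuCl(cod) (10 mol %), 1,2-dichloroethane, 40 °C, diyne added slowly by syringe pump to the monoalkyne in fourfold excess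
Reagents that add atoms: none
Why: Proposed new method: the closest known reaction type is the Cp*RuCl(cod)- or cationic monovalent rhodium-catalysed [2+2+2] cycloaddition of a tethered diyne (ynoates included) with a monoalkyne, established for tethers that close five- and six-membered rings, whereas the ortho-phenylene ether/ester tether of 15 has to close a seven-membered ring. After dissociation of cod the Cp*RuCl fragment should bind both alkynes of 15 and couple them oxidatively at their tether-bound carbons (ynoate α-carbon and oxygen-bearing ynol ether carbon), an electron-poor/electron-rich pairing that the rigid catechol holds side by side; this gives a ruthenacycle that already contains the dioxepinone. Alkyne 16 then inserts into one Ru–C bond and reductive elimination releases the benzene. Ring A therefore closes in the [2+2+2] event itself through three new C–C bonds, and the seven-membered lactone closes by annulation through the O–C(sp) and O–C(=O) links that are already present, so no aryl–oxygen bond is formed at the crowded positions. No stereocentre is formed. Cross-trimerisation must outrun homo-trimerisation, which slow addition of 15 to an excess of 16 should secure because the silylated alkyne does not readily trimerise by itself. One orientation of 16 is also needed, with the silyl carbon bonded to the methyl-bearing terminus and the ethoxy carbon to the acetal-bearing terminus; sterics (SiMe3 kept away from the branched acetal) and polarity (the nucleophilic silyl-bearing carbon of 16 meets the terminus β to the ester, the oxygen-bearing carbon meets the ynol ether-derived terminus) point the same way.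

Step 11
Reactants: 17 silylated O-ethylmollicellin A diethyl acetal
Product: 19 O-ethylmollicellin A (ring A 3-ethoxy-4-formyl), via silyl aldehyde 18 (not isolated)
Conditions: CF3CO2H–CH2Cl2–H2O (10:10:1), rt → 40 °C
Reagents that add atoms: water, O
Why: Aqueous acid hydrolyses the acetal to the aldehyde, and ipso-protodesilylation of the aryl silane should follow because the silicon-bearing carbon is ortho to ethoxy, para to aryloxy and relieved of strain between two ortho neighbours; the lactone, diaryl ether and chromanone are stable to acid.

Step 12
Reactants: 19 O-ethylmollicellin A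
Product: 20 mollicellin A
Conditions: BCl3 (3 equiv), CH2Cl2, −78 → 0 °C; aq. NaHCO3
Reagents that add atoms: none
Why: Chelation-controlled dealkylation: BCl3 bridges the formyl oxygen and the ortho ethoxy oxygen and cleaves only that ethyl–oxygen bond; the pyranone oxygen cannot chelate to its ketone, and the diaryl ether and lactone should be spared at low temperature.

## Compound list

1 | 2,3-dimethoxytoluene | Cc1cccc(OC)c1OC | starting material
2 | 2-(3,4-dimethoxy-5-methylphenyl)-4,4,5,5-tetramethyl-1,3,2-dioxaborolane | Cc1cc(B2OC(C)(C)C(C)(C)O2)cc(OC)c1OC | intermediate
3 | 3,4-dimethoxy-5-methylphenol | Cc1cc(O)cc(OC)c1OC | intermediate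
4 | 3-methylbut-2-enoic acid | CC(C)=CC(=O)O | starting material
5 | 6,7-dimethoxy-2,2,5-trimethylchroman-4-one | COc1cc2OC(C)(C)CC(=O)c2c(C)c1OC | intermediate
6 | 6,7-dihydroxy-2,2,5-trimethylchroman-4-one | Oc1cc2OC(C)(C)CC(=O)c2c(C)c1O | intermediate
7 | 7-(allyloxy)-6-hydroxy-2,2,5-trimethylchroman-4-one | C=CCOc1cc2OC(C)(C)CC(=O)c2c(C)c1O | intermediate
8 | 2,2-diethoxyacetaldehyde | CCOC(OCC)C=O | starting material
9 | 1,1-dibromo-3,3-diethoxyprop-1-ene | CCOC(OCC)C=C(Br)Br | intermediate
10 | (Z)-7-(allyloxy)-6-[(1-bromo-3,3-diethoxyprop-1-en-1-yl)oxy]-2,2,5-trimethylchroman-4-one (Br cis to the acetal carbon, trans to the vinylic H) | CCOC(OCC)/C=C(Br)/Oc1c(OCC=C)cc2OC(C)(C)CC(=O)c2c1C | intermediate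
11 | 7-(allyloxy)-6-[(3,3-diethoxyprop-1-yn-1-yl)oxy]-2,2,5-trimethylchroman-4-one | CCOC(OCC)C#COc1c(OCC=C)cc2OC(C)(C)CC(=O)c2c1C | intermediate
12 | 6-[(3,3-diethoxyprop-1-yn-1-yl)oxy]-7-hydroxy-2,2,5-trimethylchroman-4-one | CCOC(OCC)C#COc1c(O)cc2OC(C)(C)CC(=O)c2c1C | intermediate
13 | but-2-ynoic acid | CC#CC(=O)O | starting material
14 | but-2-ynoic anhydride | CC#CC(=O)OC(=O)C#CC | intermediate
15 | 6-[(3,3-diethoxyprop-1-yn-1-yl)oxy]-2,2,5-trimethyl-4-oxochroman-7-yl but-2-ynoate | CC#CC(=O)Oc1cc2OC(C)(C)CC(=O)c2c(C)c1OC#CC(OCC)OCC | intermediate
16 | ethoxy(trimethylsilyl)acetylene | CCOC#C[Si](C)(C)C | starting material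
17 | silylated O-ethylmollicellin A diethyl acetal (depsidone with ring A C-1 methyl, C-2 trimethylsilyl, C-3 ethoxy and C-4 diethoxymethyl, ring B fused to the 2,2,5-trimethylchroman-4-one) | Cc1c([Si](C)(C)C)c(OCC)c(C(OCC)OCC)c2c1C(=O)Oc1cc3c(c(C)c1O2)C(=O)CC(C)(C)O3 | intermediate
18 | silyl aldehyde (depsidone with ring A C-2 trimethylsilyl, C-3 ethoxy and C-4 formyl) | Cc1c([Si](C)(C)C)c(OCC)c(C=O)c2c1C(=O)Oc1cc3c(c(C)c1O2)C(=O)CC(C)(C)O3 | intermediate
19 | O-ethylmollicellin A (ring A C-3 ethoxy, C-4 formyl) | Cc1cc(OCC)c(C=O)c2c1C(=O)Oc1cc3c(c(C)c1O2)C(=O)CC(C)(C)O3 | intermediate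
20 | mollicellin A | Cc1cc(O)c(C=O)c2c1C(=O)Oc1cc3c(c(C)c1O2)C(=O)CC(C)(C)O3 | target

## Step count and least certain steps

Total step count: 12. Longest linear sequence: 11 steps (steps 1 to 4 and 6 to 12); step 5 is a one-step branch.

Step 10 (key step, proposed new method). What may go wrong is oligomerisation of 15 or trimerisation between molecules instead of closure of the strained seven-membered metallacycle, because a tether of this length has no model. Slow or misoriented insertion of the hindered silylated alkyne into a metallacycle substituted at both termini, and catalyst-induced decomposition of the ynol ether, are further risks. Within the same disconnection, a cationic monovalent rhodium catalyst, [Rh(cod)2]BF4 with BINAP, would be tried first. The fallback uses known chemistry only, sets out from 7 and comes back to the route at 19. Commercial 4-bromo-2-fluoro-6-methylbenzoic acid would be ethoxylated at the C–Br bond (CuI, 1,10-phenanthroline, Cs2CO3, EtOH, 110 °C; Ullmann ether synthesis) to 4-ethoxy-2-fluoro-6-methylbenzoic acid F1. Esterification (allyl bromide, K2CO3, DMF) would give allyl 4-ethoxy-2-fluoro-6-methylbenzoate F2. Magnesiation at the ring position between fluorine and ethoxy and formylation (TMPMgCl·LiCl, THF, −40 °C; then DMF) would give allyl 4-ethoxy-2-fluoro-3-formyl-6-methylbenzoate F3. The phenoxide of 7 would displace the fluoride, which is activated by the ortho formyl and ortho ester groups (Cs2CO3, DMF, 60 °C; nucleophilic aromatic substitution), to give allyl 2-{[7-(allyloxy)-2,2,5-trimethyl-4-oxochroman-6-yl]oxy}-4-ethoxy-3-formyl-6-methylbenzoate F4. Both allyl groups would be removed together (Pd(PPh3)4, morpholine, THF) to give 4-ethoxy-3-formyl-2-[(7-hydroxy-2,2,5-trimethyl-4-oxochroman-6-yl)oxy]-6-methylbenzoic acid F5. Lactonisation under dilution (2-chloro-1-methylpyridinium iodide, Et3N, CH2Cl2) would then give 19, and step 12 would follow.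

Step 8. What may go wrong is addition of the liberated phenol or phenoxide across the neighbouring ynol ether (cyclisation to a five- or six-membered cyclic ketene acetal), promoted by [Pd(allyl)(PPh3)2]+ or by protonation during work-up; slow loss of the phenol before it is acylated is a related risk. The fallback sets out from 6 and comes back to the route at 15. Mitsunobu reaction of 6 with 2-(trimethylsilyl)ethanol (PPh3, diisopropyl azodicarboxylate, THF), selective for the more acidic O-7, would give 6-hydroxy-2,2,5-trimethyl-7-[2-(trimethylsilyl)ethoxy]chroman-4-one F6. The conditions of step 6 would give (Z)-6-[(1-bromo-3,3-diethoxyprop-1-en-1-yl)oxy]-2,2,5-trimethyl-7-[2-(trimethylsilyl)ethoxy]chroman-4-one F7, and those of step 7 would give 6-[(3,3-diethoxyprop-1-yn-1-yl)oxy]-2,2,5-trimethyl-7-[2-(trimethylsilyl)ethoxy]chroman-4-one F8. Bu4NF in THF would fragment the silylethyl ether under aprotic conditions to the ammonium phenoxide, and 14 would be added to the same flask to give 15, so that the free phenol is never handled.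

Step 6. What may go wrong is sluggish coupling at the 6-hydroxyl, which has substituents in both ortho positions, with competing dehydrobromination of 9 to the bromoalkyne or a second substitution on the alkene. The fallback sets out from 7 and comes back to the route at 11. Bromination of commercial 1,1-diethoxypropan-2-one would give 1-bromo-3,3-diethoxypropan-2-one F9. O-Alkylation of 7 with it (K2CO3, acetone; SN2, little affected by the hindrance of the phenol) would give 7-(allyloxy)-6-(3,3-diethoxy-2-oxopropoxy)-2,2,5-trimethylchroman-4-one F10. Nonafluorobutanesulfonyl fluoride and a phosphazene base (tert-butylimino-tri(pyrrolidino)phosphorane) in THF would convert the more acidic α-aryloxy ketone into the enol nonaflate (Z)-1-{[7-(allyloxy)-2,2,5-trimethyl-4-oxochroman-6-yl]oxy}-3,3-diethoxyprop-1-en-2-yl nonafluorobutane-1-sulfonate F11. The same base would then eliminate the sulfonate to give 11.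

Step 2. What may go wrong is acylation at the other ortho position (between OH and OMe), or C-alkylation by the acid leading to the isomeric 4,4-dimethylchroman-2-one skeleton. The fallback sets out from 1 and comes back to the route at 5. Friedel–Crafts acetylation of 1 (AcCl, AlCl3, CH2Cl2, 0 °C), para to the conjugated 3-methoxy group, would give 1-(3,4-dimethoxy-2-methylphenyl)ethanone F12. Ketone-directed ortho C–H hydroxylation (Pd(OAc)2 cat., K2S2O8, CF3CO2H/(CF3CO)2O), which has only one free ortho position to choose, would give 1-(6-hydroxy-3,4-dimethoxy-2-methylphenyl)ethanone F13. Kabbe condensation with acetone and pyrrolidine would then give 5.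

## Further compounds

F1 | step 10 | 4-ethoxy-2-fluoro-6-methylbenzoic acid | CCOc1cc(C)c(C(=O)O)c(F)c1
F2 | step 10 | allyl 4-ethoxy-2-fluoro-6-methylbenzoate | C=CCOC(=O)c1c(C)cc(OCC)cc1F
F3 | step 10 | allyl 4-ethoxy-2-fluoro-3-formyl-6-methylbenzoate | C=CCOC(=O)c1c(C)cc(OCC)c(C=O)c1F
F4 | step 10 | allyl 2-{[7-(allyloxy)-2,2,5-trimethyl-4-oxochroman-6-yl]oxy}-4-ethoxy-3-formyl-6-methylbenzoate | C=CCOC(=O)c1c(C)cc(OCC)c(C=O)c1Oc1c(OCC=C)cc2OC(C)(C)CC(=O)c2c1C
F5 | step 10 | 4-ethoxy-3-formyl-2-[(7-hydroxy-2,2,5-trimethyl-4-oxochroman-6-yl)oxy]-6-methylbenzoic acid | CCOc1cc(C)c(C(=O)O)c(Oc2c(O)cc3OC(C)(C)CC(=O)c3c2C)c1C=O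
F6 | step 8 | 6-hydroxy-2,2,5-trimethyl-7-[2-(trimethylsilyl)ethoxy]chroman-4-one | C[Si](C)(C)CCOc1cc2OC(C)(C)CC(=O)c2c(C)c1O
F7 | step 8 | (Z)-6-[(1-bromo-3,3-diethoxyprop-1-en-1-yl)oxy]-2,2,5-trimethyl-7-[2-(trimethylsilyl)ethoxy]chroman-4-one | CCOC(OCC)/C=C(Br)/Oc1c(OCC[Si](C)(C)C)cc2OC(C)(C)CC(=O)c2c1C
F8 | step 8 | 6-[(3,3-diethoxyprop-1-yn-1-yl)oxy]-2,2,5-trimethyl-7-[2-(trimethylsilyl)ethoxy]chroman-4-one | CCOC(OCC)C#COc1c(OCC[Si](C)(C)C)cc2OC(C)(C)CC(=O)c2c1C
F9 | step 6 | 1-bromo-3,3-diethoxypropan-2-one | CCOC(OCC)C(=O)CBr
F10 | step 6 | 7-(allyloxy)-6-(3,3-diethoxy-2-oxopropoxy)-2,2,5-trimethylchroman-4-one | CCOC(OCC)C(=O)COc1c(OCC=C)cc2OC(C)(C)CC(=O)c2c1C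
F11 | step 6 | (Z)-1-{[7-(allyloxy)-2,2,5-trimethyl-4-oxochroman-6-yl]oxy}-3,3-diethoxyprop-1-en-2-yl nonafluorobutane-1-sulfonate | CCOC(OCC)/C(OS(=O)(=O)C(F)(F)C(F)(F)C(F)(F)C(F)(F)F)=C/Oc1c(OCC=C)cc2OC(C)(C)CC(=O)c2c1C
F12 | step 2 | 1-(3,4-dimethoxy-2-methylphenyl)ethanone | CC(=O)c1ccc(OC)c(OC)c1C
F13 | step 2 | 1-(6-hydroxy-3,4-dimethoxy-2-methylphenyl)ethanone | CC(=O)c1c(O)cc(OC)c(OC)c1C
A1 | alternative 1 | 3-hydroxy-5-methyl-4-(3-methylbut-2-enoyl)phenyl 3-formyl-2,4-dihydroxy-6-methylbenzoate | Cc1cc(O)c(C=O)c(O)c1C(=O)Oc1cc(O)c(C(=O)C=C(C)C)c(C)c1
A2 | alternative 1 | pyranone-opened mollicellin A (depsidone with free ring B phenol and 3-methylbut-2-enoyl ketone) | Cc1cc(O)c(C=O)c2c1C(=O)Oc1cc(O)c(C(=O)C=C(C)C)c(C)c1O2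
A3 | alternative 2 | benzyl 4-[(7-benzyloxy-2,2,5-trimethyl-4-oxochroman-6-yl)oxy]-5-(dimethoxymethyl)-2-methyl-6-oxo-6H-pyran-3-carboxylate | O=C1OC(C)=C(C(=O)OCc2ccccc2)C(Oc2c(OCc3ccccc3)cc3OC(C)(C)CC(=O)c3c2C)=C1C(OC)OC
A4 | alternative 2 | ethoxyacetylene | CCOC#C
A5 | alternative 2 | benzyl 2-[(7-benzyloxy-2,2,5-trimethyl-4-oxochroman-6-yl)oxy]-3-(dimethoxymethyl)-4-ethoxy-6-methylbenzoate | O=C(OCc1ccccc1)c1c(C)cc(OCC)c(C(OC)OC)c1Oc1c(OCc2ccccc2)cc2OC(C)(C)CC(=O)c2c1C
A6 | alternative 3 | benzyl 2-diazo-4-methyl-3-oxopent-4-enoate | C=C(C)C(=O)C(=[N+]=[N-])C(=O)OCc1ccccc1
A7 | alternative 3 | 7-(benzyloxy)-6-[(3,3-diethoxyprop-1-yn-1-yl)oxy]-2,2,5-trimethylchroman-4-one | CCOC(OCC)C#COc1c(OCc2ccccc2)cc2OC(C)(C)CC(=O)c2c1C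
A8 | alternative 3 | benzyl 3-methyl-2-(oxomethylidene)but-3-enoate | C=C(C)C(=C=O)C(=O)OCc1ccccc1
A9 | alternative 3 | benzyl 2-[(7-benzyloxy-2,2,5-trimethyl-4-oxochroman-6-yl)oxy]-3-(diethoxymethyl)-4-hydroxy-6-methylbenzoate | O=C(OCc1ccccc1)c1c(C)cc(O)c(C(OCC)OCC)c1Oc1c(OCc2ccccc2)cc2OC(C)(C)CC(=O)c2c1C
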